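Numbering: C1 lactone C=O, C2=C3, C4, C5 (NCH), C6-C8, C9 (spiro), C10-C12 (ring CH2), C13, C14 (CHMe), C15=C16, C17 (CHOH), C18=C19(Cl), C20, C21 (OCH2), C22 (NCH2). Ring A = N, C22, C2-C5; ring B = N, C5-C9.
Cuts: with a helper ketone at C11 and a helper carboxyl at C10, C9-C10 (cyclopentane) and N-C9 (ring B) are cut together. Then follow O21-C1 (lactone), C8-C9 (ketone synthesis), C16-C17 (alkynylation), C12-C13 (enolate alkylation), C13-C14 (malonate SN2), C2=C3 (metathesis), N-C22 and C4-C5.
Enabling feature: spiro C9 is shared by ring B and the cyclopentane, carries N, and stands 1,3 to C11, so N-C9-C10-C11(=O) is a Mannich retron. As a ketone, C9 lies five bonds from the ring A nitrogen (N-C5-C6-C7-C8-C9).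
Ring order: ring A first, then a 19-membered macrolactone. In one flask ring B closes (this leaves the 15-membered lactone) and the cyclopentane closes last.
Stereochemistry: C14 comes from (R)-but-3-yn-2-ol by SN2 inversion, C13 from an Evans auxiliary, C17 from a chiral zinc catalyst, and C5 from a sulfinamide auxiliary. C9 is set in the key step by C5 and C13.
Alkene geometry and helpers: anti ICl addition gives Cl trans to C17, and alkyne semihydrogenation gives 15Z. The C10 carboxyl leaves as CO2 in the key step and the C11 ketone leaves through its tosylhydrazone.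

Key step: step 23

Assumption: the SMILES is read literally, so C15=C16 is Z, Cl is trans to C17 (18E), and the centres are 5R, 9S, 13R, 14S, 17R; compounds 1, 4, 6, 10, 14, 20, 21, 23 and 24 are taken as commercial.
Remark: the descriptors at C9, C14 and C17 change along the route only because CIP priorities change; no centre is inverted after it is set.

Step 1
Reactants: 1 tert-butyl acetoacetate
Product: 2 tert-butyl (E)-3-methoxybut-2-enoate
Conditions: HC(OMe)3, cat. H2SO4, MeOH, rt
Reagents that add atoms: trimethyl orthoformate, COC(OC)OC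
Why: Acid-catalysed ketalisation and loss of methanol (enol ether formation from a β-keto ester) should give the conjugated E enol ether, which masks the later C10-C11 β-keto acid in a non-acidic form.

Step 2
Reactants: 2 tert-butyl (E)-3-methoxybut-2-enoate
Product: 3 tert-butyl (E)-4-bromo-3-methoxybut-2-enoate
Conditions: NBS, cat. (PhCO2)2, PhCF3, reflux
Reagents that add atoms: N-bromosuccinimide, O=C1CCC(=O)N1Br
Why: Wohl-Ziegler bromination of the allylic methyl group of a 3-alkoxycrotonate should give the reactive allylic bromide with the enol ether geometry kept.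

Step 3
Reactants: 4 (R)-but-3-yn-2-ol
Product: 5 (R)-but-3-yn-2-yl methanesulfonate
Conditions: MsCl, Et3N, CH2Cl2, 0 °C
Reagents that add atoms: methanesulfonyl chloride, CS(=O)(=O)Cl
Why: O-sulfonylation activates the alcohol without touching the C-O stereocentre.

Step 4
Reactants: 5 (R)-but-3-yn-2-yl methanesulfonate; 6 dimethyl malonate
Product: 7 dimethyl 2-[(2R)-but-3-yn-2-yl]malonate
Conditions: NaH, DMF, 0 to 60 °C
Reagents that add atoms: none
Why: Malonic ester alkylation by SN2 at the secondary propargylic mesylate should occur with inversion and so set C14, the soft carbanion favouring direct over allenic substitution.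

Step 5
Reactants: 7 dimethyl 2-[(2R)-but-3-yn-2-yl]malonate
Product: 9 (3R)-3-methylpent-4-ynoic acid, via malonic diacid 8 (not isolated)
Conditions: NaOH, MeOH/H2O, reflux; HCl; neat, 150 °C
Reagents that add atoms: sodium hydroxide, [Na+].[OH-]
Why: Saponification and thermal decarboxylation of the malonic acid leave the non-acidic C14 centre untouched.

Step 6
Reactants: 9 (3R)-3-methylpent-4-ynoic acid; 10 (4R)-4-benzyl-1,3-oxazolidin-2-one
Product: 12 (4R)-4-benzyl-3-[(3R)-3-methylpent-4-ynoyl]-1,3-oxazolidin-2-one, via pivalic mixed anhydride 11 (not isolated)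
Conditions: PivCl, Et3N, THF, -20 °C; then LiCl, 10, rt
Reagents that add atoms: none
Why: N-acylation of the oxazolidinone through the mixed pivalic anhydride takes place at the less hindered acyl carbon.

Step 7
Reactants: 12 (4R)-4-benzyl-3-[(3R)-3-methylpent-4-ynoyl]-1,3-oxazolidin-2-one; 3 tert-butyl (E)-4-bromo-3-methoxybut-2-enoate
Product: 13 tert-butyl (2E,5R,6R)-5-{[(4R)-4-benzyl-2-oxo-1,3-oxazolidin-3-yl]carbonyl}-3-methoxy-6-methyloct-2-en-7-ynoate
Conditions: NaN(SiMe3)2, THF, -78 °C; then 3, -78 to -40 °C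
Reagents that add atoms: none
Why: Evans alkylation: the chelated Z sodium enolate is shielded on one face by the benzyl group, so the allylic bromide should enter from the other face and set 13R whatever the C14 centre prefers.

Step 8
Reactants: 14 tert-butyl(but-3-yn-1-yloxy)dimethylsilane
Product: 15 tert-butyl{[(3E)-3-chloro-4-iodobut-3-en-1-yl]oxy}dimethylsilane
Conditions: ICl, CH2Cl2, -78 to -20 °C, dark
Reagents that add atoms: iodine monochloride, ClI
Why: In this electrophilic iodochlorination of a terminal alkyne, chloride opens the bridged iodonium ion anti at the internal carbon, which should give the E isomer with I trans to Cl, the geometry that later places Cl trans to C17.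

Step 9
Reactants: 15 tert-butyl{[(3E)-3-chloro-4-iodobut-3-en-1-yl]oxy}dimethylsilane
Product: 16 (2E)-5-[(tert-butyldimethylsilyl)oxy]-3-chloropent-2-enal
Conditions: Pd(PPh3)4 (cat.), CO (3 atm), Bu3SnH (slow addition), THF, 50 °C
Reagents that add atoms: carbon monoxide, [C-]#[O+]
Why: Palladium-catalysed reductive carbonylation (formylation) of a vinyl iodide with CO and tin hydride proceeds with retention at the C-I carbon and leaves the much slower C-Cl bond alone.

Step 10
Reactants: 13 tert-butyl (2E,5R,6R)-5-{[(4R)-4-benzyl-2-oxo-1,3-oxazolidin-3-yl]carbonyl}-3-methoxy-6-methyloct-2-en-7-ynoate; 16 (2E)-5-[(tert-butyldimethylsilyl)oxy]-3-chloropent-2-enal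
Product: 17 tert-butyl (2E,5R,6R,9S,10E)-5-{[(4R)-4-benzyl-2-oxo-1,3-oxazolidin-3-yl]carbonyl}-13-[(tert-butyldimethylsilyl)oxy]-11-chloro-9-hydroxy-3-methoxy-6-methyltrideca-2,10-dien-7-ynoate
Conditions: ZnMe2, (R,R)-ProPhenol (cat.), Ph3PO (cat.), toluene, 0 °C
Reagents that add atoms: none
Why: Zinc-ProPhenol asymmetric alkynylation of an α,β-unsaturated aldehyde: the dinuclear zinc alkoxide binds the enal and should deliver the alkynylzinc of 13 to the Re face of C17, which sets 17S (the target's 17R once the alkyne is reduced).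

Step 11
Reactants: 17 propargylic alcohol (name as in step 10)
Product: 18 tert-butyl (2E,5R,6R,9S,10E)-5-{[(4R)-4-benzyl-2-oxo-1,3-oxazolidin-3-yl]carbonyl}-13-[(tert-butyldimethylsilyl)oxy]-9-[(tert-butyldiphenylsilyl)oxy]-11-chloro-3-methoxy-6-methyltrideca-2,10-dien-7-ynoate
Conditions: TBDPSCl, imidazole, cat. DMAP, DMF, rt
Reagents that add atoms: tert-butyl(chloro)diphenylsilane, CC(C)(C)[Si](Cl)(c1ccccc1)c1ccccc1
Why: O-silylation gives an acid-stable ether that keeps O17 out of the lactonisation and should survive the acid of the key step.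

Step 12
Reactants: 18 imide (name as in step 11)
Product: 19 tert-butyl (2E,5R,6R,9S,10E)-13-[(tert-butyldimethylsilyl)oxy]-9-[(tert-butyldiphenylsilyl)oxy]-11-chloro-5-[(ethylsulfanyl)carbonyl]-3-methoxy-6-methyltrideca-2,10-dien-7-ynoate
Conditions: EtSH, n-BuLi, THF, 0 °C
Reagents that add atoms: ethanethiol, CCS
Why: Thiolysis of the N-acyl oxazolidinone by lithium thiolate attacks the exocyclic carbonyl even of hindered imides and is too weakly basic to epimerise C13.

Step 13
Reactants: 20 2-(bromomethyl)acrylic acid; 21 2-(trimethylsilyl)ethanol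
Product: 22 2-(trimethylsilyl)ethyl 2-(bromomethyl)acrylate
Conditions: DCC, cat. DMAP, CH2Cl2, 0 °C
Reagents that add atoms: none
Why: Steglich esterification installs a fluoride-labile ester for C1 under neutral conditions that spare the allylic bromide.

Step 14
Reactants: 23 4-[(tert-butyldimethylsilyl)oxy]butanal; 24 (R)-2-methylpropane-2-sulfinamide
Product: 25 (R,E)-N-{4-[(tert-butyldimethylsilyl)oxy]butylidene}-2-methylpropane-2-sulfinamide
Conditions: CuSO4 (anhydrous), CH2Cl2, rt
Reagents that add atoms: none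
Why: Dehydrative condensation of an aldehyde with tert-butanesulfinamide should give the E sulfinimine.

Step 15
Reactants: 25 (R,E)-N-{4-[(tert-butyldimethylsilyl)oxy]butylidene}-2-methylpropane-2-sulfinamide
Product: 26 (R)-N-{(4R)-7-[(tert-butyldimethylsilyl)oxy]hept-1-en-4-yl}-2-methylpropane-2-sulfinamide
Conditions: allylMgBr, CH2Cl2, -78 °C
Reagents that add atoms: allylmagnesium bromide, C=CC[Mg]Br
Why: Sulfinimine allylation (Ellman auxiliary): in CH2Cl2 magnesium is held by the sulfinyl oxygen in a six-membered chair, so allyl should add to the Si face of C5 and set 5R.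

Step 16
Reactants: 26 homoallylic sulfinamide (name as in step 15); 22 2-(trimethylsilyl)ethyl 2-(bromomethyl)acrylate
Product: 27 2-(trimethylsilyl)ethyl 2-{[{(4R)-7-[(tert-butyldimethylsilyl)oxy]hept-1-en-4-yl}((R)-tert-butylsulfinyl)amino]methyl}acrylate
Conditions: NaH, DMF, 0 °C; then 22
Reagents that add atoms: none
Why: N-alkylation of the sulfinamide anion by the doubly activated allylic bromide forms N-C22, direct and allylic substitution giving the same product.

Step 17
Reactants: 27 diene (name as in step 16)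
Product: 28 2-(trimethylsilyl)ethyl (6R)-1-[(R)-tert-butylsulfinyl]-6-{3-[(tert-butyldimethylsilyl)oxy]propyl}-1,2,5,6-tetrahydropyridine-3-carboxylate
Conditions: second-generation Grubbs catalyst (cat.), CH2Cl2, reflux
Reagents that add atoms: none
Why: Ring-closing metathesis of the terminal allyl alkene with the 1,1-disubstituted acrylate closes ring A and forms the trisubstituted C2=C3 enoate, while the sulfinyl group stays on as N-protection.

Step 18
Reactants: 28 ring A silyl ether (name as in step 17)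
Product: 29 2-(trimethylsilyl)ethyl (6R)-1-[(R)-tert-butylsulfinyl]-6-(3-hydroxypropyl)-1,2,5,6-tetrahydropyridine-3-carboxylate
Conditions: HF·pyridine, pyridine, THF, 0 °C to rt
Reagents that add atoms: none
Why: Buffered HF cleaves the primary silyl ether, while the silylethyl ester (which needs free fluoride ion) and the sulfinamide (which needs strong acid) should stay.

Step 19
Reactants: 29 ring A alcohol (name as in step 18)
Product: 30 2-(trimethylsilyl)ethyl (6R)-1-[(R)-tert-butylsulfinyl]-6-(3-iodopropyl)-1,2,5,6-tetrahydropyridine-3-carboxylate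
Conditions: I2, PPh3, imidazole, CH2Cl2, 0 °C
Reagents that add atoms: iodine, II
Why: Appel iodination turns the primary alcohol at C8 into the iodide faster than the reagent can touch the fully substituted sulfinamide.

Step 20
Reactants: 30 ring A iodide (name as in step 19); 19 thioester (name as in step 12)
Product: 32 (5R,13R,14R,17S)-C9 ketone: silylethyl ester of the N-[(R)-tert-butylsulfinyl] ring A acid; C5 chain C6-C8 to C9=O; C13 CH2C(OMe)=CHCO2tBu (E); C14 Me; C15≡C16; C17 OTBDPS; (E)-C18=C19(Cl); C21 OTBS, via alkylzinc iodide 31 (not isolated)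
Conditions: Zn dust (BrCH2CH2Br, TMSCl), THF, 40 °C; then 19, PdCl2(PPh3)2 (cat.), toluene, rt
Reagents that add atoms: none
Why: Fukuyama coupling of an alkylzinc iodide with a thioester forms the C8-C9 ketone under neutral conditions that tolerate esters, the enol ether, the alkyne and the vinyl chloride and should not enolise C13.

Step 21
Reactants: 32 C9 ketone (name as in step 20)
Product: 33 (5R,13R,14R,17S)-seco acid: as 32 but C1 CO2H and C21 OH free
Conditions: TBAF, AcOH (1:1), THF, 0 °C to rt
Reagents that add atoms: none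
Why: Fluoride attacks the small SiMe3 group of the ester (fragmentation to ethene) and the primary silyl ether faster than the hindered secondary TBDPS ether, and the acetic acid buffer protects the C13 centre.

Step 22
Reactants: 33 seco acid (name as in step 21)
Product: 34 (5R,13R,14R,17S)-19-membered macrolactone: as 33 with O21 acylated by C1
Conditions: 2-methyl-6-nitrobenzoic anhydride, DMAP, CH2Cl2 (1 mM, slow addition), rt
Reagents that add atoms: none
Why: Shiina macrolactonisation of the only free alcohol with the ring A acid at high dilution closes a large, unstrained ring at room temperature.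

Step 23
Reactants: 34 macrolactone (name as in step 22)
Product: 38 (5R,9R,13R,14R,17S)-spiro ketone: the target skeleton with C11=O; C15≡C16; C17 OTBDPS, via amino keto acid 35 (not isolated), via iminium carboxylate 36 (not isolated), via Mannich acid 37 (not isolated)
Conditions: TFA/CH2Cl2/H2O (10:10:1), 0 °C to rt; evaporate; NaOAc/AcOH buffer (pH 5), THF/H2O, rt to 45 °C
Reagents that add atoms: water, O
Why: Proposed new method: aqueous TFA removes the N-sulfinyl group, the tert-butyl ester and the enol ether of 34, so the ring A amine, the C9 ketone and a C10 β-keto acid face each other inside the 19-membered ring (35); the amine adds to C9 (6-exo-trig) and loses water to give ring B iminium 36, the enol carbon C10 then attacks C9 (5-(enolendo)-exo-trig, the mode of the 1,4-diketone to cyclopentenone aldol), and 37 loses CO2 to give 38. The closest known reaction types are the Robinson-Schöpf condensation, in which a β-keto acid adds to a cyclic iminium ion near pH 5 and then decarboxylates, and intramolecular Mannich closures on ketiminium ions that give α-tertiary amines; the five-membered carbocycle and the transannular setting are new. C9 is the only lasting new stereocentre (C10 of 37 is erased with CO2): C10 should enter axially, anti to the developing nitrogen lone pair on the half-chair of 36 that keeps H5 pseudoaxial and hence syn to H5, which leaves the branched C13 equatorial and cis to C4 as in the target. This path pays allylic 1,3-strain between C14 and C22 in 36, but the Mannich addition before loss of CO2 and the β-amino ketone to enone-amine exchange after it are reversible, and the C9 epimer would need C13 axial under ring B or C4 and C10 syn-diaxial, so equilibration should also end at 38. The step needs C10 and not the ring B enamine carbon C8 (aldol attack on C11) to be the nucleophile, which the carboxyl at C10 secures by raising the enol content at C10 and lowering the electrophilicity of C11. It also needs C13 to keep its configuration, which the strain of a tetrasubstituted exocyclic C9=C13 enamine against C22 and the mild temperature should secure.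

Step 24
Reactants: 38 spiro ketone (name as in step 23)
Product: 39 C11 tosylhydrazone of 38
Conditions: TsNHNH2, cat. AcOH, EtOH, 50 °C
Reagents that add atoms: p-toluenesulfonyl hydrazide, Cc1ccc(S(=O)(=O)NN)cc1
Why: Hydrazone formation should be easy at the unhindered cyclopentanone carbonyl, which is flanked by two CH2 groups and is the only ketone left.

Step 25
Reactants: 39 C11 tosylhydrazone of 38
Product: 40 (5R,9S,13R,14R,17S)-15,16-didehydro-17-O-TBDPS derivative of the target
Conditions: catecholborane, CHCl3, -10 to 0 °C; then NaOAc·3H2O, reflux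
Reagents that add atoms: none
Why: Caglioti-type deoxygenation (hydride addition to the tosylhydrazone, then loss of sulfinate and N2 from the diazene) turns C11 into CH2 without touching the lactone, alkyne or vinyl chloride.

Step 26
Reactants: 40 silyl ether (name as in step 25)
Product: 41 (5R,9S,13R,14R,17S)-15,16-didehydro derivative of the target (propargylic alcohol)
Conditions: TBAF, AcOH, THF, rt
Reagents that add atoms: none
Why: Buffered fluoride desilylation frees O17 and unloads the alkyne sterically before its reduction.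

Step 27
Reactants: 41 propargylic alcohol (name as in step 26)
Product: 42 target, (5R,9S,13R,14S,17R,15Z,18E)
Conditions: H2 (1 atm), Pd/CaCO3 poisoned with Pb(OAc)2, quinoline, EtOAc, rt, stopped at one equivalent of H2
Reagents that add atoms: none
Why: Lindlar semihydrogenation delivers both hydrogens syn to the alkyne and should give the Z C15=C16 alkene, the trisubstituted enoate and the chloroalkene being much slower substrates.

Compound list
1 | tert-butyl acetoacetate | CC(=O)CC(=O)OC(C)(C)C | starting material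
2 | tert-butyl (E)-3-methoxybut-2-enoate | C/C(OC)=C\C(=O)OC(C)(C)C | intermediate
3 | tert-butyl (E)-4-bromo-3-methoxybut-2-enoate | BrC/C(OC)=C\C(=O)OC(C)(C)C | intermediate
4 | (R)-but-3-yn-2-ol | C[C@@H](O)C#C | starting material
5 | (R)-but-3-yn-2-yl methanesulfonate | C[C@@H](OS(C)(=O)=O)C#C | intermediate
6 | dimethyl malonate | COC(=O)CC(=O)OC | starting material
7 | dimethyl 2-[(2R)-but-3-yn-2-yl]malonate | C[C@H](C(C(=O)OC)C(=O)OC)C#C | intermediate
8 | 2-[(2R)-but-3-yn-2-yl]malonic acid | C[C@H](C(C(=O)O)C(=O)O)C#C | intermediate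
9 | (3R)-3-methylpent-4-ynoic acid | C[C@H](CC(=O)O)C#C | intermediate
10 | (4R)-4-benzyl-1,3-oxazolidin-2-one | O=C1N[C@H](Cc2ccccc2)CO1 | starting material
11 | (3R)-3-methylpent-4-ynoic pivalic anhydride | C[C@H](CC(=O)OC(=O)C(C)(C)C)C#C | intermediate
12 | (4R)-4-benzyl-3-[(3R)-3-methylpent-4-ynoyl]-1,3-oxazolidin-2-one | C[C@H](CC(=O)N1[C@H](Cc2ccccc2)COC1=O)C#C | intermediate
13 | tert-butyl (2E,5R,6R)-5-{[(4R)-4-benzyl-2-oxo-1,3-oxazolidin-3-yl]carbonyl}-3-methoxy-6-methyloct-2-en-7-ynoate | C[C@@H](C#C)[C@@H](C/C(OC)=C\C(=O)OC(C)(C)C)C(=O)N1[C@H](Cc2ccccc2)COC1=O | intermediate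
14 | tert-butyl(but-3-yn-1-yloxy)dimethylsilane | C#CCCO[Si](C)(C)C(C)(C)C | starting material
15 | tert-butyl{[(3E)-3-chloro-4-iodobut-3-en-1-yl]oxy}dimethylsilane | I/C=C(/Cl)CCO[Si](C)(C)C(C)(C)C | intermediate
16 | (2E)-5-[(tert-butyldimethylsilyl)oxy]-3-chloropent-2-enal | O=C/C=C(/Cl)CCO[Si](C)(C)C(C)(C)C | intermediate
17 | tert-butyl (2E,5R,6R,9S,10E)-5-{[(4R)-4-benzyl-2-oxo-1,3-oxazolidin-3-yl]carbonyl}-13-[(tert-butyldimethylsilyl)oxy]-11-chloro-9-hydroxy-3-methoxy-6-methyltrideca-2,10-dien-7-ynoate | C[C@@H](C#C[C@@H](O)/C=C(/Cl)CCO[Si](C)(C)C(C)(C)C)[C@@H](C/C(OC)=C\C(=O)OC(C)(C)C)C(=O)N1[C@H](Cc2ccccc2)COC1=O | intermediate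
18 | 9-O-TBDPS ether of 17 | C[C@@H](C#C[C@@H](O[Si](c1ccccc1)(c1ccccc1)C(C)(C)C)/C=C(/Cl)CCO[Si](C)(C)C(C)(C)C)[C@@H](C/C(OC)=C\C(=O)OC(C)(C)C)C(=O)N1[C@H](Cc2ccccc2)COC1=O | intermediate
19 | tert-butyl (2E,5R,6R,9S,10E)-13-[(tert-butyldimethylsilyl)oxy]-9-[(tert-butyldiphenylsilyl)oxy]-11-chloro-5-[(ethylsulfanyl)carbonyl]-3-methoxy-6-methyltrideca-2,10-dien-7-ynoate | C[C@@H](C#C[C@@H](O[Si](c1ccccc1)(c1ccccc1)C(C)(C)C)/C=C(/Cl)CCO[Si](C)(C)C(C)(C)C)[C@@H](C/C(OC)=C\C(=O)OC(C)(C)C)C(=O)SCC | intermediate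
20 | 2-(bromomethyl)acrylic acid | C=C(CBr)C(=O)O | starting material
21 | 2-(trimethylsilyl)ethanol | C[Si](C)(C)CCO | starting material
22 | 2-(trimethylsilyl)ethyl 2-(bromomethyl)acrylate | C=C(CBr)C(=O)OCC[Si](C)(C)C | intermediate
23 | 4-[(tert-butyldimethylsilyl)oxy]butanal | O=CCCCO[Si](C)(C)C(C)(C)C | starting material
24 | (R)-2-methylpropane-2-sulfinamide | CC(C)(C)[S@@](=O)N | starting material
25 | (R,E)-N-{4-[(tert-butyldimethylsilyl)oxy]butylidene}-2-methylpropane-2-sulfinamide | CC(C)(C)[S@@](=O)/N=C/CCCO[Si](C)(C)C(C)(C)C | intermediate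
26 | (R)-N-{(4R)-7-[(tert-butyldimethylsilyl)oxy]hept-1-en-4-yl}-2-methylpropane-2-sulfinamide | CC(C)(C)[S@@](=O)N[C@@H](CC=C)CCCO[Si](C)(C)C(C)(C)C | intermediate
27 | 2-(trimethylsilyl)ethyl 2-{[{(4R)-7-[(tert-butyldimethylsilyl)oxy]hept-1-en-4-yl}((R)-tert-butylsulfinyl)amino]methyl}acrylate | CC(C)(C)[S@@](=O)N(CC(=C)C(=O)OCC[Si](C)(C)C)[C@@H](CC=C)CCCO[Si](C)(C)C(C)(C)C | intermediate
28 | 2-(trimethylsilyl)ethyl (6R)-1-[(R)-tert-butylsulfinyl]-6-{3-[(tert-butyldimethylsilyl)oxy]propyl}-1,2,5,6-tetrahydropyridine-3-carboxylate | CC(C)(C)[S@@](=O)N1CC(C(=O)OCC[Si](C)(C)C)=CC[C@H]1CCCO[Si](C)(C)C(C)(C)C | intermediate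
29 | 2-(trimethylsilyl)ethyl (6R)-1-[(R)-tert-butylsulfinyl]-6-(3-hydroxypropyl)-1,2,5,6-tetrahydropyridine-3-carboxylate | CC(C)(C)[S@@](=O)N1CC(C(=O)OCC[Si](C)(C)C)=CC[C@H]1CCCO | intermediate
30 | 2-(trimethylsilyl)ethyl (6R)-1-[(R)-tert-butylsulfinyl]-6-(3-iodopropyl)-1,2,5,6-tetrahydropyridine-3-carboxylate | CC(C)(C)[S@@](=O)N1CC(C(=O)OCC[Si](C)(C)C)=CC[C@H]1CCCI | intermediate
31 | alkylzinc iodide from 30 (C8-ZnI) | CC(C)(C)[S@@](=O)N1CC(C(=O)OCC[Si](C)(C)C)=CC[C@H]1CCC[Zn]I | intermediate
32 | (5R,13R,14R,17S)-C9 ketone (ring A silylethyl ester, N-sulfinyl; C13 CH2C(OMe)=CHCO2tBu; C15≡C16; C17 OTBDPS; (E)-C18=C19(Cl); C21 OTBS) | CC(C)(C)[S@@](=O)N1CC(C(=O)OCC[Si](C)(C)C)=CC[C@H]1CCCC(=O)[C@H](C/C(OC)=C\C(=O)OC(C)(C)C)[C@@H](C)C#C[C@@H](O[Si](c2ccccc2)(c2ccccc2)C(C)(C)C)/C=C(/Cl)CCO[Si](C)(C)C(C)(C)C | intermediate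
33 | (5R,13R,14R,17S)-seco acid (C1 CO2H, C21 OH) | CC(C)(C)[S@@](=O)N1CC(C(=O)O)=CC[C@H]1CCCC(=O)[C@H](C/C(OC)=C\C(=O)OC(C)(C)C)[C@@H](C)C#C[C@@H](O[Si](c2ccccc2)(c2ccccc2)C(C)(C)C)/C=C(/Cl)CCO | intermediate
34 | (5R,13R,14R,17S)-19-membered macrolactone | CC(C)(C)[S@@](=O)N1CC2=CC[C@H]1CCCC(=O)[C@H](C/C(OC)=C\C(=O)OC(C)(C)C)[C@@H](C)C#C[C@@H](O[Si](c3ccccc3)(c3ccccc3)C(C)(C)C)/C=C(/Cl)CCOC2=O | intermediate
35 | amino keto acid (ring A NH; C9=O; C13 CH2C(=O)CH2CO2H) | N1CC2=CC[C@H]1CCCC(=O)[C@H](CC(=O)CC(=O)O)[C@@H](C)C#C[C@@H](O[Si](c3ccccc3)(c3ccccc3)C(C)(C)C)/C=C(/Cl)CCOC2=O | intermediate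
36 | ring B iminium carboxylate (N+=C9; 15-membered lactone) | C[C@H]1C#C[C@@H](O[Si](c4ccccc4)(c4ccccc4)C(C)(C)C)/C=C(/Cl)CCOC(=O)C2=CC[C@H]3CCCC(=[N+]3C2)[C@@H]1CC(=O)CC(=O)[O-] | intermediate
37 | (5R,9S,13R,14R,17S)-Mannich acid (spiro cyclopentanone, C11=O, CO2H at C10, C10 epimers) | C[C@H]1C#C[C@@H](O[Si](c5ccccc5)(c5ccccc5)C(C)(C)C)/C=C(/Cl)CCOC(=O)C2=CC[C@H]3CCC[C@]4(C(C(=O)O)C(=O)C[C@H]14)N3C2 | intermediate
38 | (5R,9R,13R,14R,17S)-spiro ketone (C11=O; C15≡C16; C17 OTBDPS) | C[C@H]1C#C[C@@H](O[Si](c5ccccc5)(c5ccccc5)C(C)(C)C)/C=C(/Cl)CCOC(=O)C2=CC[C@H]3CCC[C@]4(CC(=O)C[C@H]14)N3C2 | intermediate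
39 | C11 tosylhydrazone of 38 | C[C@H]1C#C[C@@H](O[Si](c5ccccc5)(c5ccccc5)C(C)(C)C)/C=C(/Cl)CCOC(=O)C2=CC[C@H]3CCC[C@]4(CC(=NNS(=O)(=O)c5ccc(C)cc5)C[C@H]14)N3C2 | intermediate
40 | (5R,9S,13R,14R,17S)-15,16-didehydro-17-O-TBDPS derivative of the target | C[C@H]1C#C[C@@H](O[Si](c5ccccc5)(c5ccccc5)C(C)(C)C)/C=C(/Cl)CCOC(=O)C2=CC[C@H]3CCC[C@]4(CCC[C@H]14)N3C2 | intermediate
41 | (5R,9S,13R,14R,17S)-15,16-didehydro derivative of the target | C[C@H]1C#C[C@@H](O)/C=C(/Cl)CCOC(=O)C2=CC[C@H]3CCC[C@]4(CCC[C@H]14)N3C2 | intermediate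
42 | CNP0129639.4, (5R,9S,13R,14S,17R,15Z,18E) | C[C@H]1/C=C\[C@@H](O)/C=C(/Cl)CCOC(=O)C2=CC[C@H]3CCC[C@]4(CCC[C@H]14)N3C2 | target

Total step count: 27
Longest linear sequence: 16 steps (3-7, 10-12, 20-27)

Steps most likely to fail

1. Step 23.
- What may go wrong: attack on the wrong face of C9. C13 may epimerise through the exocyclic enamine. CO2 may be lost early, followed by aldol attack of the ring B enamine on C11.
- Fallback: it sets out from 34 and comes back at 38. The order of bond formation is reversed, and each event is of a known type.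
- Brief HCl in MeOH at 0 °C removes only the sulfinyl group, and allyl chloroformate with NaHCO3 caps the amine as N-Alloc macrolactone F1.
- 1 M aqueous HCl in THF hydrolyses the enol ether to β-keto ester F2.
- Piperidinium acetate in hot toluene closes C9=C10 by intramolecular Knoevenagel condensation to cyclopentenone ester F3.
- Pd(PPh3)4 with dimedone frees the amine. It adds to C9 of the doubly activated alkene in a transannular aza-Michael addition, which is reversible and hence thermodynamic at C9, and gives spiro β-keto ester F4.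
- TFA in CH2Cl2 with gentle warming removes the tert-butyl group and CO2 to give 38.

2. Step 10.
- What may go wrong: slow addition and weak facial control with the β-chloro enal, or drift of the enal geometry by reversible conjugate addition during a long reaction.
- Fallback: it sets out from 13 and 16 and comes back at 17. C17 is set by ketone reduction instead of C-C bond formation.
- Ligand-free addition with Zn(OTf)2 and Et3N in toluene gives the C17-epimeric carbinols F5.
- Dess-Martin periodinane oxidises them to ynone F6.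
- CBS reduction with (S)-Me-CBS and catecholborane at -78 °C treats the alkynyl group as the small substituent and should give 17.

3. Step 27.
- What may go wrong: over-reduction, hydrogenolysis of the vinylic chlorine, or stalling because the amine binds palladium and the alkyne is flanked by two branched carbons.
- Fallback: it sets out from 40 and comes back at 42. Hydrogen is delivered through boron instead of a metal surface.
- Dicyclohexylborane in THF adds syn to the alkyne to give alkenylborane F7.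
- Acetic acid cleaves the C-B bond with retention to give Z-alkene silyl ether F8.
- TBAF buffered with AcOH removes the silyl group and gives 42.

Further compounds
F1 | step 23 | N-Alloc macrolactone (34 with N-CO2-allyl in place of N-sulfinyl) | C=CCOC(=O)N1CC2=CC[C@H]1CCCC(=O)[C@H](C/C(OC)=C\C(=O)OC(C)(C)C)[C@@H](C)C#C[C@@H](O[Si](c3ccccc3)(c3ccccc3)C(C)(C)C)/C=C(/Cl)CCOC2=O
F2 | step 23 | N-Alloc β-keto ester (C13 CH2C(=O)CH2CO2tBu) | C=CCOC(=O)N1CC2=CC[C@H]1CCCC(=O)[C@H](CC(=O)CC(=O)OC(C)(C)C)[C@@H](C)C#C[C@@H](O[Si](c3ccccc3)(c3ccccc3)C(C)(C)C)/C=C(/Cl)CCOC2=O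
F3 | step 23 | N-Alloc cyclopentenone ester (C9=C10(CO2tBu)-C11=O) | C=CCOC(=O)N1CC2=CC[C@H]1CCCC3=C(C(=O)OC(C)(C)C)C(=O)C[C@@H]3[C@@H](C)C#C[C@@H](O[Si](c4ccccc4)(c4ccccc4)C(C)(C)C)/C=C(/Cl)CCOC2=O
F4 | step 23 | spiro β-keto ester (tert-butyl ester of 37) | C[C@H]1C#C[C@@H](O[Si](c5ccccc5)(c5ccccc5)C(C)(C)C)/C=C(/Cl)CCOC(=O)C2=CC[C@H]3CCC[C@]4(C(C(=O)OC(C)(C)C)C(=O)C[C@H]14)N3C2
F5 | step 10 | C17-epimeric carbinols (17 without control at C17) | C[C@@H](C#CC(O)/C=C(/Cl)CCO[Si](C)(C)C(C)(C)C)[C@@H](C/C(OC)=C\C(=O)OC(C)(C)C)C(=O)N1[C@H](Cc2ccccc2)COC1=O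
F6 | step 10 | ynone (C17=O) | C[C@@H](C#CC(=O)/C=C(/Cl)CCO[Si](C)(C)C(C)(C)C)[C@@H](C/C(OC)=C\C(=O)OC(C)(C)C)C(=O)N1[C@H](Cc2ccccc2)COC1=O
F7 | step 27 | alkenylborane (dicyclohexylboryl at C15, one regioisomer drawn) | C[C@H]1/C(B(C5CCCCC5)C5CCCCC5)=C\[C@@H](O[Si](c5ccccc5)(c5ccccc5)C(C)(C)C)/C=C(/Cl)CCOC(=O)C2=CC[C@H]3CCC[C@]4(CCC[C@H]14)N3C2
F8 | step 27 | Z-alkene silyl ether (17-O-TBDPS ether of 42) | C[C@H]1/C=C\[C@@H](O[Si](c5ccccc5)(c5ccccc5)C(C)(C)C)/C=C(/Cl)CCOC(=O)C2=CC[C@H]3CCC[C@]4(CCC[C@H]14)N3C2
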